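**Plan**

1. Numbering: chroman ring O1, C2–C4, C4a, C5–C8, C8a; side chain C1'–C12' outward from C2. The retrosynthesis first removes two silyl groups, then cuts C4'–C5', the bond between the methyl-bearing olefinic carbon C4' and the methylene C5'.
2. Enabling feature: C4' is an sp2 carbon of the trisubstituted C3'=C4' olefin and C5' is a primary sp3 carbon. Both can therefore sit as nucleophiles on one boron atom (alkenyllithium plus alkyl boronic ester) and be joined by an iodine-triggered 1,2-shift (Zweifel olefination), which also fixes the E geometry by inverting a (Z)-iodoalkene.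
3. Iodoalkene half: cuts at C3'=C4' (iodo-Wittig), at the terminal olefin of a linalool-derived chain (oxidative cleavage), at O1–C8a (Pd C–O coupling) and at C4–C4a (B-alkyl Suzuki coupling). The pyran ring, the only ring made, closes after arene and chain are joined and before the two halves meet.
4. Boronate half: cuts at C11'=C12' (cross-metathesis), C9'–C10' (allylboration) and C7'=C8' (cross-metathesis with methacrolein).
5. Stereochemistry: C2 (R) is carried unchanged from (R)-linalool; C9' (R) comes from a chiral phosphoric acid-catalysed allylboration; C7'=C8' (E) from the metathesis; C3'=C4' (E) from the stereospecific key step.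

Key step: step 12

Assumption: commercial (R)-(−)-linalool of high enantiomeric purity is used; no later step can raise the optical purity at C2 above that of this lot.

**Step 1**
Reactants: 1 4-amino-3-methylphenol
Product: 2 2-methyl-4-(triisopropylsilyloxy)aniline
Conditions: i-Pr3SiCl, imidazole, DMF, 0 °C to rt
Reagents that add atoms: triisopropylsilyl chloride CC(C)[Si](Cl)(C(C)C)C(C)C
Why: Imidazole-promoted silyl ether formation should occur at the more acidic phenol oxygen in preference to the aniline nitrogen, any N-silyl product being hydrolysed on work-up.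

**Step 2**
Reactants: 2 2-methyl-4-(triisopropylsilyloxy)aniline
Product: 3 2-iodo-6-methyl-4-(triisopropylsilyloxy)aniline
Conditions: N-iodosuccinimide, MeCN, 0 °C, dark
Reagents that add atoms: N-iodosuccinimide O=C1CCC(=O)N1I
Why: Electrophilic aromatic iodination should go to the only free position ortho to the amino group (the future C4a), because NH2 is the strongest director and its para position is blocked.

**Step 3**
Reactants: 3 2-iodo-6-methyl-4-(triisopropylsilyloxy)aniline
Product: 4 (4-bromo-3-iodo-5-methylphenoxy)triisopropylsilane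
Conditions: t-BuONO, CuBr2, MeCN, 0 °C to 60 °C
Reagents that add atoms: copper dibromide [Cu+2].[Br-].[Br-]
Why: Non-aqueous Sandmeyer bromination (diazotisation by the alkyl nitrite, bromine transfer from CuBr2) should replace NH2 by Br at the future C8a without acid strong enough to cleave the aryl silyl ether.

**Step 4**
Reactants: 4 (4-bromo-3-iodo-5-methylphenoxy)triisopropylsilane; 5 (R)-linalool
Product: 7 (R)-1-[2-bromo-3-methyl-5-(triisopropylsilyloxy)phenyl]-3,7-dimethyloct-6-en-3-ol, via B-alkyl-9-BBN adduct 6 (not isolated)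
Conditions: 5, 9-BBN-H (1.3 equiv), THF, rt; then 4, PdCl2(dppf) (5 mol%), aq K3PO4, DMF, rt to 40 °C
Reagents that add atoms: none
Why: 9-BBN hydroboration should select the monosubstituted vinyl group over the trisubstituted olefin, and the B-alkyl Suzuki–Miyaura coupling should then occur at the C–I bond, which adds to zerovalent palladium far faster than the doubly ortho-flanked C–Br bond; the linalool carbinol centre is untouched and becomes C2.

**Step 5**
Reactants: 7 (R)-1-[2-bromo-3-methyl-5-(triisopropylsilyloxy)phenyl]-3,7-dimethyloct-6-en-3-ol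
Product: 8 (R)-2,8-dimethyl-2-(4-methylpent-3-en-1-yl)-6-(triisopropylsilyloxy)chromane
Conditions: Pd(OAc)2 (5 mol%), 2-(di-tert-butylphosphino)-1,1'-binaphthyl (6 mol%), Cs2CO3, toluene, 80 °C
Reagents that add atoms: none
Why: Palladium-catalysed intramolecular C–O coupling (Buchwald–Hartwig etherification) of a tertiary alkoxide, which has no β-hydrogen on the carbinol carbon, should close the six-membered pyran ring at O1–C8a without breaking the C2–O bond, so C2 keeps its configuration.

**Step 6**
Reactants: 8 (R)-2,8-dimethyl-2-(4-methylpent-3-en-1-yl)-6-(triisopropylsilyloxy)chromane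
Product: 9 3-[(S)-2,8-dimethyl-6-(triisopropylsilyloxy)chroman-2-yl]propanal (S by priority change only; same spatial arrangement)
Conditions: OsO4 (2 mol%), NaIO4 (4 equiv), 2,6-lutidine, dioxane/H2O 3:1, rt
Reagents that add atoms: osmium tetroxide O=[Os](=O)(=O)=O (catalytic oxygen carrier); sodium periodate [Na+].[O-]I(=O)(=O)=O (terminal oxidant)
Why: Lemieux–Johnson cleavage should dihydroxylate the only olefin and cleave the diol to the C3' aldehyde, with 2,6-lutidine suppressing over-oxidation and the aryl silyl ether inert.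

**Step 7**
Reactants: 9 3-[(S)-2,8-dimethyl-6-(triisopropylsilyloxy)chroman-2-yl]propanal
Product: 10 (R)-2-[(Z)-4-iodopent-3-en-1-yl]-2,8-dimethyl-6-(triisopropylsilyloxy)chromane
Conditions: [Ph3PEt]I, n-BuLi, THF, rt; I2, −78 °C; NaN(SiMe3)2, −20 °C; then 9, −78 °C to −20 °C
Reagents that add atoms: ethyltriphenylphosphonium iodide CC[P+](c1ccccc1)(c1ccccc1)c1ccccc1.[I-]; iodine II
Why: Stork–Zhao-type Wittig olefination with the α-iodo ylide Ph3P=C(I)CH3 should give the (Z)-2-iodo-2-alkene under kinetic control, with iodine cis to the chain as the key step requires.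

**Step 8**
Reactants: 11 2-(but-3-en-1-yl)-4,4,5,5-tetramethyl-1,3,2-dioxaborolane; 12 methacrolein
Product: 13 (E)-2-methyl-5-(4,4,5,5-tetramethyl-1,3,2-dioxaborolan-2-yl)pent-2-enal
Conditions: 12 (4 equiv), RuCl2(=CH-2-(i-PrO)C6H4)(H2IMes) (second-generation Hoveyda–Grubbs catalyst, 3 mol%), CH2Cl2, 40 °C
Reagents that add atoms: none
Why: Olefin cross-metathesis of a terminal olefin with the 1,1-disubstituted, electron-poor methacrolein (which does not homodimerise) should give the conjugated trisubstituted enal as the favoured E isomer, the alkyl boronic ester being inert to the ruthenium carbene.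

**Step 9**
Reactants: 13 (E)-2-methyl-5-(4,4,5,5-tetramethyl-1,3,2-dioxaborolan-2-yl)pent-2-enal
Product: 15 (4R,5E)-5-methyl-8-(4,4,5,5-tetramethyl-1,3,2-dioxaborolan-2-yl)octa-1,5-dien-4-ol, via O-boryl ether 14 (not isolated)
Conditions: allyl-Bpin (1.2 equiv), (R)-3,3'-bis(2,4,6-triisopropylphenyl)-1,1'-binaphthyl-2,2'-diyl hydrogen phosphate ((R)-TRIP, 5 mol%), toluene, −30 °C; aq NaHCO3 work-up
Reagents that add atoms: allylboronic acid pinacol ester C=CCB1OC(C)(C)C(C)(C)O1
Why: Chiral phosphoric acid-catalysed allylboration through a chair-like six-membered transition state should, with (R)-TRIP, deliver the allyl group to the Re face of the enal and set C9' as (R); the alkyl boronic ester of the substrate carries no allyl group and stays a spectator.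

**Step 10**
Reactants: 15 (4R,5E)-5-methyl-8-(4,4,5,5-tetramethyl-1,3,2-dioxaborolan-2-yl)octa-1,5-dien-4-ol
Product: 16 tert-butyldimethyl{[(4R,5E)-5-methyl-8-(4,4,5,5-tetramethyl-1,3,2-dioxaborolan-2-yl)octa-1,5-dien-4-yl]oxy}silane
Conditions: t-BuMe2SiCl, imidazole, DMF, rt
Reagents that add atoms: tert-butyldimethylsilyl chloride CC(C)(C)[Si](C)(C)Cl
Why: Standard silyl ether formation should mask the allylic hydroxyl, whose acidic proton would otherwise quench the alkenyllithium of the key step.

**Step 11**
Reactants: 16 tert-butyldimethyl{[(4R,5E)-5-methyl-8-(4,4,5,5-tetramethyl-1,3,2-dioxaborolan-2-yl)octa-1,5-dien-4-yl]oxy}silane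
Product: 17 tert-butyl{[(5R,6E)-2,6-dimethyl-9-(4,4,5,5-tetramethyl-1,3,2-dioxaborolan-2-yl)nona-2,6-dien-5-yl]oxy}dimethylsilane
Conditions: 2-methyl-2-butene (large excess), RuCl2(=CHPh)(PCy3)(H2IMes) (second-generation Grubbs catalyst, 5 mol%), CH2Cl2, rt to 35 °C
Reagents that add atoms: 2-methyl-2-butene CC=C(C)C
Why: Olefin cross-metathesis of the terminal vinyl group with 2-methyl-2-butene should install the isopropylidene terminus, while the trisubstituted C7'=C8' olefin and the trisubstituted product are too hindered for secondary metathesis.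

**Step 12**
Reactants: 10 (R)-2-[(Z)-4-iodopent-3-en-1-yl]-2,8-dimethyl-6-(triisopropylsilyloxy)chromane; 17 tert-butyl{[(5R,6E)-2,6-dimethyl-9-(4,4,5,5-tetramethyl-1,3,2-dioxaborolan-2-yl)nona-2,6-dien-5-yl]oxy}dimethylsilane
Product: 21 bis-silyl ether of sargachromanol C (6-O-triisopropylsilyl and 9'-O-tert-butyldimethylsilyl; 2R and 9'R; 3'E and 7'E), via alkenyllithium 18 (not isolated), via lithium boronate complex 19 (not isolated), via beta-iodo boronic ester 20 (not isolated)
Conditions: 10 (1.2 equiv), t-BuLi (2.4 equiv), Et2O/THF, −78 °C; 17 (1.0 equiv), THF, −78 °C; I2 (1.3 equiv), THF/MeOH, −78 °C; NaOMe (3 equiv), MeOH, −78 °C to 0 °C; aq Na2S2O3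
Reagents that add atoms: none
Why: Zweifel olefination: iodine–lithium exchange with retention should give alkenyllithium 18, which adds to the boron atom of 17 to give complex 19 with C4' and C5' both bound to boron as nucleophilic carbons; iodine then attacks the electron-rich C3'=C4' bond at C3', the primary alkyl group (C5') migrates from boron to C4' anti to the new C–I bond (1,2-metallate shift) to give 20, and methoxide triggers anti elimination of boron and iodine. The closest known reaction type is the Zweifel coupling of alkenyllithiums with primary alkyl pinacol boronic esters to trisubstituted olefins, an oxidative union of two carbon nucleophiles that needs no transition metal. No ring is closed and no lasting stereocentre is formed; the two sp3 centres of 20 are transient, and either diastereomeric pair from attack on the two olefin faces collapses to the same olefin. Anti addition followed by anti elimination inverts the olefin geometry, so the (Z)-iodoalkene (boron cis to C2') should give the (E)-C3'=C4' olefin with C5' trans to C2'. The step needs iodine to select the boronate-activated olefin over the two other trisubstituted olefins and the arene, which the negative charge on boron should secure at −78 °C with only a small excess of iodine, and it needs migration of the alkyl group alone, which the non-migrating pinacolato oxygens secure. Both silyl ethers lack acidic hydrogens and should tolerate t-BuLi and cold methoxide.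

**Step 13**
Reactants: 21 bis-silyl ether of sargachromanol C
Product: 22 sargachromanol C
Conditions: Bu4NF (4 equiv), AcOH (4 equiv), THF, rt to 40 °C, under argon
Reagents that add atoms: none
Why: Fluoride-mediated desilylation should cleave both the aryl triisopropylsilyl ether and the secondary tert-butyldimethylsilyl ether, the acetic acid buffer keeping the air-sensitive chromanol from standing as its phenoxide.

**Compound list**

1 | 4-amino-3-methylphenol | Nc1ccc(O)cc1C | starting material
2 | 2-methyl-4-(triisopropylsilyloxy)aniline | Nc1ccc(O[Si](C(C)C)(C(C)C)C(C)C)cc1C | intermediate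
3 | 2-iodo-6-methyl-4-(triisopropylsilyloxy)aniline | Nc1c(I)cc(O[Si](C(C)C)(C(C)C)C(C)C)cc1C | intermediate
4 | (4-bromo-3-iodo-5-methylphenoxy)triisopropylsilane | Brc1c(I)cc(O[Si](C(C)C)(C(C)C)C(C)C)cc1C | intermediate
5 | (R)-linalool, (3R)-3,7-dimethylocta-1,6-dien-3-ol | CC(C)=CCC[C@@](C)(O)C=C | starting material
6 | (S)-1-(9-borabicyclo[3.3.1]nonan-9-yl)-3,7-dimethyloct-6-en-3-ol (B-alkyl-9-BBN adduct; S by priority change only) | CC(C)=CCC[C@@](C)(O)CCB1C2CCCC1CCC2 | intermediate
7 | (R)-1-[2-bromo-3-methyl-5-(triisopropylsilyloxy)phenyl]-3,7-dimethyloct-6-en-3-ol | CC(C)=CCC[C@@](C)(O)CCc1cc(O[Si](C(C)C)(C(C)C)C(C)C)cc(C)c1Br | intermediate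
8 | (R)-2,8-dimethyl-2-(4-methylpent-3-en-1-yl)-6-(triisopropylsilyloxy)chromane | CC(C)=CCC[C@]1(C)CCc2cc(O[Si](C(C)C)(C(C)C)C(C)C)cc(C)c2O1 | intermediate
9 | 3-[(S)-2,8-dimethyl-6-(triisopropylsilyloxy)chroman-2-yl]propanal | O=CCC[C@]1(C)CCc2cc(O[Si](C(C)C)(C(C)C)C(C)C)cc(C)c2O1 | intermediate
10 | (R)-2-[(Z)-4-iodopent-3-en-1-yl]-2,8-dimethyl-6-(triisopropylsilyloxy)chromane | C/C(I)=C/CC[C@]1(C)CCc2cc(O[Si](C(C)C)(C(C)C)C(C)C)cc(C)c2O1 | intermediate
11 | 2-(but-3-en-1-yl)-4,4,5,5-tetramethyl-1,3,2-dioxaborolane | C=CCCB1OC(C)(C)C(C)(C)O1 | starting material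
12 | methacrolein (2-methylprop-2-enal) | CC(=C)C=O | starting material
13 | (E)-2-methyl-5-(4,4,5,5-tetramethyl-1,3,2-dioxaborolan-2-yl)pent-2-enal | O=C/C(C)=C/CCB1OC(C)(C)C(C)(C)O1 | intermediate
14 | O-(pinacolboryl) ether of 15 | C=CC[C@@H](OB1OC(C)(C)C(C)(C)O1)/C(C)=C/CCB2OC(C)(C)C(C)(C)O2 | intermediate
15 | (4R,5E)-5-methyl-8-(4,4,5,5-tetramethyl-1,3,2-dioxaborolan-2-yl)octa-1,5-dien-4-ol | C=CC[C@@H](O)/C(C)=C/CCB1OC(C)(C)C(C)(C)O1 | intermediate
16 | tert-butyldimethyl{[(4R,5E)-5-methyl-8-(4,4,5,5-tetramethyl-1,3,2-dioxaborolan-2-yl)octa-1,5-dien-4-yl]oxy}silane | C=CC[C@@H](O[Si](C)(C)C(C)(C)C)/C(C)=C/CCB1OC(C)(C)C(C)(C)O1 | intermediate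
17 | tert-butyl{[(5R,6E)-2,6-dimethyl-9-(4,4,5,5-tetramethyl-1,3,2-dioxaborolan-2-yl)nona-2,6-dien-5-yl]oxy}dimethylsilane | CC(C)=CC[C@@H](O[Si](C)(C)C(C)(C)C)/C(C)=C/CCB1OC(C)(C)C(C)(C)O1 | intermediate
18 | alkenyllithium from 10 (lithium in place of iodine, geometry retained) | C/C([Li])=C/CC[C@]1(C)CCc2cc(O[Si](C(C)C)(C(C)C)C(C)C)cc(C)c2O1 | intermediate
19 | lithium boronate complex (boron bound to C4' of 18 and to C5' of 17) | [Li+].C/C(=C/CC[C@]1(C)CCc2cc(O[Si](C(C)C)(C(C)C)C(C)C)cc(C)c2O1)[B-]1(CC/C=C(C)/[C@H](O[Si](C)(C)C(C)(C)C)CC=C(C)C)OC(C)(C)C(C)(C)O1 | intermediate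
20 | beta-iodo boronic ester (anti adduct; one of two diastereomers shown, the other is epimeric at both new centres) | CC(C)=CC[C@@H](O[Si](C)(C)C(C)(C)C)/C(C)=C/CC[C@](C)(B1OC(C)(C)C(C)(C)O1)[C@H](I)CC[C@]1(C)CCc2cc(O[Si](C(C)C)(C(C)C)C(C)C)cc(C)c2O1 | intermediate
21 | bis-silyl ether of sargachromanol C (6-O-triisopropylsilyl, 9'-O-tert-butyldimethylsilyl) | CC(C)=CC[C@@H](O[Si](C)(C)C(C)(C)C)/C(C)=C/CC/C(C)=C/CC[C@]1(C)CCc2cc(O[Si](C(C)C)(C(C)C)C(C)C)cc(C)c2O1 | intermediate
22 | sargachromanol C | CC(C)=CC[C@@H](O)/C(C)=C/CC/C(C)=C/CC[C@]1(C)CCc2cc(O)cc(C)c2O1 | target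

**Step count**

Total: 13 steps. Longest linear sequence: 9 steps (steps 1–7, 12, 13); steps 8–11 form the second branch.

**Steps most likely to fail**

Step 12. The boronate complex may form incompletely with the hindered alkenyllithium. Iodine may be consumed by the other olefins. Methoxide may cleave the aryl silyl ether early, after which residual iodine could iodinate the ring. Any non-stereospecific elimination would erode the E geometry. The fallback sets out from 9 and joins the halves by a stereoretentive cross-coupling instead. Colvin homologation of 9 (LiC(N2)SiMe3, THF, −78 °C to rt) should give the terminal alkyne F1. Deprotonation with n-BuLi and methylation with MeI should give the 2-alkyne F2. Hydrozirconation with Cp2Zr(H)Cl (THF, 50 °C, equilibration placing zirconium next to the methyl group) and iodinolysis should give the (E)-iodoalkene F3 by syn addition. B-alkyl Suzuki–Miyaura coupling of F3 with 17 (Pd(OAc)2, SPhos, K3PO4, toluene/H2O, 80 °C) proceeds with retention and comes back to the route at 21.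

Step 7. The iodo ylide may decompose before it meets the aldehyde. Incomplete iodination of the ethylidene ylide would give the iodine-free olefin. The Z selectivity may erode. The fallback sets out from 9. Corey–Fuchs dibromo-olefination (CBr4, PPh3, CH2Cl2, 0 °C) should give the 1,1-dibromoalkene F4. Trans-selective Negishi monomethylation (MeZnCl, PdCl2(DPEphos), THF, 0 °C to rt) replaces the less hindered bromine, the one trans to the chain, and should give the (Z)-bromoalkene F5. Bromine–lithium exchange of F5 with t-BuLi gives the same alkenyllithium, so the route is rejoined at 18 within step 12.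

Step 5. Oxidative addition into the doubly ortho-substituted, electron-rich C–Br bond may be slow, and reduction of the C–Br bond may compete with C–O reductive elimination. The fallback sets out from 3 and closes the same O1–C8a bond through an aryl cation instead of a palladium alkoxide. B-alkyl Suzuki–Miyaura coupling of iodoaniline 3 with borane 6 (PdCl2(dppf), aq K3PO4, DMF, rt) should give the amino alcohol F6. Diazotisation (NOBF4, MeCN, −30 °C) should give the arenediazonium tetrafluoroborate F7. Heterolytic loss of nitrogen on warming (1,2-dichloroethane, 60–80 °C) should let the tethered tertiary hydroxyl capture the aryl cation in a six-membered closure, as in the classical chroman synthesis from o-aminophenyl alkanols. The C2–O bond is never broken, and the route is rejoined at 8.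

**Further compounds**

F1 | step 12 | (R)-2-(but-3-yn-1-yl)-2,8-dimethyl-6-(triisopropylsilyloxy)chromane | C#CCC[C@]1(C)CCc2cc(O[Si](C(C)C)(C(C)C)C(C)C)cc(C)c2O1
F2 | step 12 | (R)-2,8-dimethyl-2-(pent-3-yn-1-yl)-6-(triisopropylsilyloxy)chromane | CC#CCC[C@]1(C)CCc2cc(O[Si](C(C)C)(C(C)C)C(C)C)cc(C)c2O1
F3 | step 12 | (R)-2-[(E)-4-iodopent-3-en-1-yl]-2,8-dimethyl-6-(triisopropylsilyloxy)chromane | C/C(I)=C\CC[C@]1(C)CCc2cc(O[Si](C(C)C)(C(C)C)C(C)C)cc(C)c2O1
F4 | step 7 | (R)-2-(4,4-dibromobut-3-en-1-yl)-2,8-dimethyl-6-(triisopropylsilyloxy)chromane | BrC(Br)=CCC[C@]1(C)CCc2cc(O[Si](C(C)C)(C(C)C)C(C)C)cc(C)c2O1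
F5 | step 7 | (R)-2-[(Z)-4-bromopent-3-en-1-yl]-2,8-dimethyl-6-(triisopropylsilyloxy)chromane | C/C(Br)=C/CC[C@]1(C)CCc2cc(O[Si](C(C)C)(C(C)C)C(C)C)cc(C)c2O1
F6 | step 5 | (R)-1-[2-amino-3-methyl-5-(triisopropylsilyloxy)phenyl]-3,7-dimethyloct-6-en-3-ol | CC(C)=CCC[C@@](C)(O)CCc1cc(O[Si](C(C)C)(C(C)C)C(C)C)cc(C)c1N
F7 | step 5 | 2-[(R)-3-hydroxy-3,7-dimethyloct-6-en-1-yl]-6-methyl-4-(triisopropylsilyloxy)benzenediazonium tetrafluoroborate | CC(C)=CCC[C@@](C)(O)CCc1cc(O[Si](C(C)C)(C(C)C)C(C)C)cc(C)c1[N+]#N.F[B-](F)(F)F
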